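**The decision.** In a one-step world the rate follows the catalyst charged, so speed is simply bought with more D. This flask has more steps, so before the next run we ask what a charge above 0.40 mM of D buys.

Q 20 mM; Z 19.0 mM; D 0.40 mM

    Q + D → D + G (k1 = 0.0561 /M/s)
    D + G ⇌ D.G (K2 = 1580 /M, k2 = 0.0294 /M/s)
    Z + D ⇌ Z.D, settled at all times (K3 = 82.8 /M)
    Z + D.G → D + E (k4 = 0.0279 /M/s)

1. the form that holds most of the catalyst when 10 % of the Q are converted (D.G / D / Z.D)
2. its share of the catalyst then
3. factor on the rate of making E when 10 % of the Q are converted if D is charged twice over
4. factor on the rate when 10 % of the Q are converted if D is charged at 4.0 mM instead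

**Free share.** Z is charged far above D, so we hold it at its charge. The balance with D then leaves the free share at 38.9 %: one over one plus K3 times Z, the part of the catalyst not held as Z.D. Comparing the forms gives Z.D as the largest, at 61.1 %.

**The clock.** We work with the fraction of Q left, which falls in a pseudo-first-order way at k1 times free D. The mark of 10 % conversion therefore comes at 3.36 h. D.G follows G with a lag of 0.506 h, set by its loss to Z and its undoing.

**Catch-up.** With G rising steadily, D.G at the mark stands at a fraction of its steady level, which depends on the lag over the time to the mark. That catch-up is 84.9 %. The rate at the mark goes with the charge times the catch-up, since G there is about the same for each charge. A doubled charge reaches the mark in half the time, so its catch-up is 70.9 % and the factor is 1.67. At 4.0 mM the catch-up drops to 26.9 %, and the factor is 3.17. Per unit of D, we reckon, the doubled charge keeps 83.5 % of the rate at the mark and the charge of 4.0 mM keeps 31.7 %, so of these two it is the doubled charge we would try next.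

**The forecast.** It names Z.D at 58.6 %, with factors 1.7 and 2.9, the added catalyst leaving D.G “further behind its steady level”. Its share stands below ours, since ours counts no D.G.

**The flask.** Z.D holds 58.7 %, with D at 37.9 % and D.G at 3.45 %. The factors are 1.69 and 2.99.

**Held catalyst.** With the joining of Z and D taken away, the rate at the mark becomes 1.94 times the actual one, less than one over the free share, 2.57. In the flask with 4.0 mM of D, Z is drawn down to 16.6 mM, so the free share gives Z.D 57.8 %, against a reading of 57.4 %. Z.D gives way later in the first flask: after 300 h Z stands at 0.822 %, with Z.D at 0.584 % against D.G at 54.2 %.

(The constants used here are invented; the flask was simulated.)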